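**Plan**
- Retrosynthetic cuts: (a) the ring bond C5–C10, the central σ-bond of the hexa-1,5-diene C2=C1–C10–C5–C4=C3 formed by the vinyl group on the quaternary ring carbon and the 2-propenyl group on the neighbouring ring CH; (b) the C8 ester; (c) C5–C4; (d) C8–C9; (e) C6–C7.
- Enabling feature: each end of the C5–C10 bond is the substituted terminus of an allyl unit, so the only carbocycle can be closed last by joining two allyl fragments of like polarity, B2pin2 reversing the polarity of one.
- Forward chain assembly: Baylis–Hillman adduct → (Z)-allyl bromide → indium Barbier addition to (S)-glyceraldehyde acetonide (C6–C7) → vinylogous Mukaiyama aldol (C8–C9 and the C10=C1–C2 arm) → esterification → Nozaki–Hiyama–Kishi coupling (C4 arm) → one-flask borylation/allyl–allyl cyclisation → deprotection.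
- Stereochemistry: C6 by Felkin–Anh addition to (S)-glyceraldehyde acetonide, whose own stereocentre later becomes the C5 aldehyde carbon; C7 from the (Z)-allylindium (syn addition); C8 by Felkin/1,3-anti control; the acyl centre from the (S)-Roche ester.
- C5 and C10 arise together in the ring closure: chair-like 3,3'-reductive elimination, (E)-allyl geometry, C7 and C8 substituents equatorial.
- Helpers (dioxolane, PMB and TBS ethers, tert-butyl ester, the two carbonates) are all removed by the end.

Key step: step 18

Remark: locants follow the elemane skeleton: C10 = quaternary ring carbon (C14 methyl, C1=C2 vinyl), C9 = ring CH2, C8 = acyloxy carbon, C7 = carbon bearing the acrylic acid (C11, C12 acid, C13 methylene), C6 = carbinol carbon, C5 = ring CH bearing C4(=C3H2)–C15H2OH. TBS = tert-butyldimethylsilyl, PMB = 4-methoxybenzyl.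
Remark: 2-[(4-methoxybenzyl)oxy]acetaldehyde and (S)-glyceraldehyde acetonide are taken as purchasable; the latter is used freshly distilled because it oligomerises on storage.

Step 1
Reactants: 1 tert-butyl acrylate; 2 2-[(4-methoxybenzyl)oxy]acetaldehyde
Product: 3 tert-butyl 3-hydroxy-4-[(4-methoxybenzyl)oxy]-2-methylidenebutanoate (racemic)
Conditions: DABCO (0.3 equiv), dioxane/H2O 1:1, rt
Reagents that add atoms: none
Why: Morita–Baylis–Hillman reaction of an activated α-alkoxy aldehyde with an acrylate; the racemic carbinol centre is flattened in step 2.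

Step 2
Reactants: 3 Baylis–Hillman adduct
Product: 4 tert-butyl (2Z)-2-(bromomethyl)-4-[(4-methoxybenzyl)oxy]but-2-enoate
Conditions: NBS, Me2S, CH2Cl2, 0 °C to rt
Reagents that add atoms: N-bromosuccinimide, O=C1CCC(=O)N1Br
Why: Corey–Kim-type activation of the alcohol as its alkoxysulfonium salt followed by SN2' delivery of bromide should give the conjugated trisubstituted acrylate as the thermodynamically preferred (Z) isomer (CH2OPMB cis to CH2Br).

Step 3
Reactants: 4 (Z)-allyl bromide; 5 (S)-2,2-dimethyl-1,3-dioxolane-4-carbaldehyde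
Product: 7 tert-butyl (3R,4R)-4-[(4S)-2,2-dimethyl-1,3-dioxolan-4-yl]-4-hydroxy-3-{[(4-methoxybenzyl)oxy]methyl}-2-methylidenebutanoate, via allylindium reagent 6 (not isolated)
Conditions: indium powder, THF/H2O 1:1, rt
Reagents that add atoms: none
Why: Indium-mediated Barbier allylation reacts at the γ-carbon through a six-membered cyclic transition state in which the (Z) γ-substituent is axial, which sets C7 syn to the new hydroxyl, while Felkin–Anh attack anti to the dioxolane C–O bond of the (S)-aldehyde sets C6; the tert-butyl ester keeps the γ-hydroxy ester from lactonising.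

Step 4
Reactants: 7 homoallylic alcohol
Product: 8 C6 TBS ether of 7
Conditions: tBuMe2SiOTf, 2,6-lutidine, CH2Cl2, −78 °C
Reagents that add atoms: tert-butyldimethylsilyl triflate, CC(C)(C)[Si](C)(C)OS(=O)(=O)C(F)(F)F
Why: Silylation of the hindered secondary alcohol with the silyl triflate blocks lactonisation onto C12 for the rest of the route.

Step 5
Reactants: 8 silyl ether
Product: 9 primary alcohol (C8 hydroxymethyl, PMB removed)
Conditions: DDQ, CH2Cl2/pH 7 buffer, 0 °C
Reagents that add atoms: none
Why: Oxidative PMB cleavage (benzylic hydride abstraction, hydrolysis of the oxocarbenium ion) should leave the silyl ether, acetonide and acrylate untouched.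

Step 6
Reactants: 9 primary alcohol
Product: 10 aldehyde (C8 formyl)
Conditions: Dess–Martin periodinane, NaHCO3, CH2Cl2, 0 °C; used crude
Reagents that add atoms: none
Why: Dess–Martin oxidation under buffered, non-basic conditions should give the α-branched β,γ-unsaturated aldehyde without epimerisation at C7 or migration of the double bond.

Step 7
Reactants: 11 3-methylbut-2-enal
Product: 12 (E)-trimethyl[(3-methylbuta-1,3-dien-1-yl)oxy]silane
Conditions: Me3SiOTf, Et3N, Et2O, 0 °C
Reagents that add atoms: trimethylsilyl triflate, C[Si](C)(C)OS(=O)(=O)C(F)(F)F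
Why: O-silylation of the enal and γ-deprotonation by the amine (silyl dienol ether formation) gives the vinylogous nucleophile.

Step 8
Reactants: 10 aldehyde; 12 silyl dienol ether
Product: 13 (E)-δ-hydroxy enal (C8 carbinol; C2 formyl on the C10=C1 alkene)
Conditions: BF3·OEt2, CH2Cl2, −78 °C; aqueous quench
Reagents that add atoms: none
Why: Vinylogous Mukaiyama aldol addition through the γ-terminus should give the (E)-enal, and C8 is set by Felkin–Anh attack (hydroxyl syn to the acrylate-bearing α-substituent) reinforced by 1,3-anti induction from the β-silyloxy group, the two effects being matched in this α,β-anti aldehyde.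

Step 9
Reactants: 14 methyl (S)-3-hydroxy-2-methylpropanoate
Product: 15 methyl (S)-3-[(tert-butyldimethylsilyl)oxy]-2-methylpropanoate
Conditions: tBuMe2SiCl, imidazole, CH2Cl2, rt
Reagents that add atoms: tert-butyldimethylsilyl chloride, CC(C)(C)[Si](C)(C)Cl
Why: Standard silylation of the primary alcohol of the Roche ester; the stereocentre is untouched.

Step 10
Reactants: 15 silylated Roche ester
Product: 16 (S)-3-[(tert-butyldimethylsilyl)oxy]-2-methylpropanoic acid
Conditions: LiOH, THF/H2O, 0 °C to rt; then dilute HCl to pH 4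
Reagents that add atoms: lithium hydroxide, [Li+].[OH-]
Why: Saponification of an unhindered methyl ester at low temperature should proceed without epimerisation of the α-centre.

Step 11
Reactants: 13 δ-hydroxy enal; 16 acid
Product: 17 C8 ester of 13 with the (S)-3-silyloxy-2-methylpropanoyl group
Conditions: EDC·HCl, DMAP, CH2Cl2, 0 °C to rt
Reagents that add atoms: none
Why: Steglich esterification acylates the only free hydroxyl and creates no new stereocentre.

Step 12
Reactants: 17 ester enal
Product: 18 primary (E)-allylic alcohol (C2 hydroxymethyl)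
Conditions: NaBH4, CeCl3·7H2O, MeOH, −40 °C
Reagents that add atoms: none
Why: Luche reduction is 1,2-selective for the enal and should leave the acrylate, both esters and the silyl ethers alone.

Step 13
Reactants: 18 allylic alcohol
Product: 20 α-silyloxy aldehyde (C5 formyl), via triol 19 (not isolated)
Conditions: H5IO6, EtOAc, 0 °C to rt
Reagents that add atoms: none
Why: Periodic acid hydrolyses the terminal acetonide and cleaves the resulting glycol in the same flask (Malaprade cleavage), so that the former glyceraldehyde stereocentre becomes the C5 aldehyde carbon.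

Step 14
Reactants: 21 prop-2-yn-1-ol
Product: 22 2-iodoprop-2-en-1-ol
Conditions: NaI, Me3SiCl, H2O, MeCN, rt
Reagents that add atoms: sodium iodide, [Na+].[I-]
Why: Markovnikov hydroiodination of the terminal alkyne by hydrogen iodide generated in the flask.

Step 15
Reactants: 22 2-iodoprop-2-en-1-ol
Product: 23 tert-butyl[(2-iodoprop-2-en-1-yl)oxy]dimethylsilane
Conditions: tBuMe2SiCl, imidazole, CH2Cl2, 0 °C
Reagents that add atoms: tert-butyldimethylsilyl chloride, CC(C)(C)[Si](C)(C)Cl
Why: Standard silylation of the primary allylic alcohol.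

Step 16
Reactants: 20 aldehyde; 23 alkenyl iodide
Product: 25 bis-allylic diol (C2 primary OH; C5 secondary OH as a mixture of epimers), via alkenylchromium reagent 24 (not isolated)
Conditions: CrCl2 (6 equiv), NiCl2 (2 mol%), DMSO, rt
Reagents that add atoms: none
Why: Nozaki–Hiyama–Kishi coupling adds the alkenylchromium species chemoselectively to the aldehyde in the presence of esters, the acrylate and the free allylic alcohol; the new carbinol centre need not be controlled because it is erased in step 18.

Step 17
Reactants: 25 diol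
Product: 27 C2 methyl carbonate and C5 tert-butyl carbonate, via mono(methyl carbonate) 26 (not isolated)
Conditions: ClCO2Me (1.0 equiv), pyridine, CH2Cl2, −30 °C; then Boc2O, DMAP, rt
Reagents that add atoms: methyl chloroformate, COC(=O)Cl; di-tert-butyl dicarbonate, CC(C)(C)OC(=O)OC(=O)OC(C)(C)C
Why: Carbonate formation: methyl chloroformate reacts first at the unhindered primary allylic alcohol and Boc2O/DMAP then converts the hindered secondary one, giving two allylic carbonates of different ionisation rate.

Step 18
Reactants: 27 mixed bis-carbonate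
Product: 29 protected elemane (cyclohexane closed; vinyl on C10, 2-propenyl unit on C5), via allylboronate 28 (not isolated)
Conditions: B2pin2 (1.0 equiv), Pd2(dba)3 (5 mol%), THF, 25 °C; then 1,2-bis(diphenylphosphino)benzene (12 mol%), THF (5 mM), 60 °C
Reagents that add atoms: none
Why: Proposed new method: zerovalent palladium should first ionise the unhindered primary methyl carbonate, whose methoxide lets B2pin2 convert that allyl unit into the linear (E)-allylboronate 28; the diphosphine complex then ionises the tert-butyl carbonate at C5, the tert-butoxide activates the tethered boronate, and transmetalation gives a bis(η1-allyl) divalent palladium species with the metal bridging C2 and C3, from which 3,3'-reductive elimination joins C10 to C5 and leaves the C1=C2 and C4=C3 alkenes. The closest known reaction types are the intermolecular branch-selective coupling of allylboronates with allylic carbonates under Pd/small-bite-angle diphosphine catalysis, the Pd-catalysed borylation of allylic carbonates with B2pin2 and the cyclisation of bis-allylic dihalides by zerovalent nickel, none of which has been shown as a catalytic ring closure that builds a quaternary centre next to a tertiary one. The cyclohexane closes as a transannular bond formation inside an eleven-membered palladacycle through a chair-like seven-membered reductive-elimination array, the metal playing the part of the C2–C3 bond of a Cope rearrangement. C10 is fixed by the (E) geometry of the trisubstituted allyl unit (tether pseudo-equatorial, methyl pseudo-axial) and C5 by the need for both alkenyl arms to be equatorial on the forming chair, whose face is chosen by C7 and C8 keeping their substituents equatorial and leaving only the C6 silyloxy group axial; the C5 carbinol configuration of 27 is lost in the π-allyl, so both epimers converge. The step needs single borylation (methyl versus tert-butyl carbonate, primary versus hindered secondary, one equivalent of diboron, two temperature stages), 3,3' instead of 1,1' or 1,3' coupling (the chelating diphosphine enforces the bis(η1) geometry) and ring closure over oligomerisation (high dilution).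

Step 19
Reactants: 29 protected elemane
Product: 31 carboxylic acid (C12 free; three TBS ethers retained), via trimethylsilyl ester 30 (not isolated)
Conditions: Me3SiOTf, 2,6-lutidine, CH2Cl2, 0 °C; then pH 5 aqueous buffer
Reagents that add atoms: none
Why: Silyl-triflate cleavage of the tert-butyl ester (O-silylation, loss of isobutene, hydrolysis of the silyl ester on work-up) spares the secondary alkyl ester and the silyl ethers and frees the acid while the C6 oxygen is still silylated, so that it cannot lactonise.

Step 20
Reactants: 31 acid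
Product: 32 2-[(1S,2S,3R,4S,6S)-4-ethenyl-2-hydroxy-6-{[(2S)-3-hydroxy-2-methylpropanoyl]oxy}-3-(3-hydroxyprop-1-en-2-yl)-4-methylcyclohexyl]prop-2-enoic acid (target)
Conditions: Bu4NF, AcOH, THF, 0 to 40 °C; work-up at pH 4 to 5
Reagents that add atoms: none
Why: Fluoride-mediated desilylation buffered with acetic acid should remove the three TBS groups without lactonisation of the acid onto the C6 hydroxyl or acyl migration, the C6 and C8 oxygens being trans on the ring.

**Compound list**
1 | tert-butyl acrylate | C=CC(=O)OC(C)(C)C | starting material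
2 | 2-[(4-methoxybenzyl)oxy]acetaldehyde | COc1ccc(COCC=O)cc1 | starting material
3 | tert-butyl 3-hydroxy-4-[(4-methoxybenzyl)oxy]-2-methylidenebutanoate (racemic) | COc1ccc(COCC(O)C(=C)C(=O)OC(C)(C)C)cc1 | intermediate
4 | tert-butyl (2Z)-2-(bromomethyl)-4-[(4-methoxybenzyl)oxy]but-2-enoate | COc1ccc(COC/C=C(\CBr)C(=O)OC(C)(C)C)cc1 | intermediate
5 | (S)-2,2-dimethyl-1,3-dioxolane-4-carbaldehyde | O=C[C@@H]1COC(C)(C)O1 | starting material
6 | allylindium reagent from 4, drawn as the dibromoindium species | COc1ccc(COC/C=C(\C[In](Br)Br)C(=O)OC(C)(C)C)cc1 | intermediate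
7 | tert-butyl (3R,4R)-4-[(4S)-2,2-dimethyl-1,3-dioxolan-4-yl]-4-hydroxy-3-{[(4-methoxybenzyl)oxy]methyl}-2-methylidenebutanoate | COc1ccc(COC[C@@H](C(=C)C(=O)OC(C)(C)C)[C@@H](O)[C@@H]2COC(C)(C)O2)cc1 | intermediate
8 | C6 TBS ether of 7 | COc1ccc(COC[C@@H](C(=C)C(=O)OC(C)(C)C)[C@@H](O[Si](C)(C)C(C)(C)C)[C@@H]2COC(C)(C)O2)cc1 | intermediate
9 | primary alcohol from 8 (C8 hydroxymethyl) | OC[C@@H](C(=C)C(=O)OC(C)(C)C)[C@@H](O[Si](C)(C)C(C)(C)C)[C@@H]1COC(C)(C)O1 | intermediate
10 | aldehyde from 9 (C8 formyl) | O=C[C@@H](C(=C)C(=O)OC(C)(C)C)[C@@H](O[Si](C)(C)C(C)(C)C)[C@@H]1COC(C)(C)O1 | intermediate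
11 | 3-methylbut-2-enal | CC(C)=CC=O | starting material
12 | (E)-trimethyl[(3-methylbuta-1,3-dien-1-yl)oxy]silane | C=C(C)/C=C/O[Si](C)(C)C | intermediate
13 | (E)-δ-hydroxy enal; C6, C7 and C8 configured as in 32 | O=C/C=C(\C)C[C@H](O)[C@@H](C(=C)C(=O)OC(C)(C)C)[C@@H](O[Si](C)(C)C(C)(C)C)[C@@H]1COC(C)(C)O1 | intermediate
14 | methyl (S)-3-hydroxy-2-methylpropanoate | C[C@@H](CO)C(=O)OC | starting material
15 | methyl (S)-3-[(tert-butyldimethylsilyl)oxy]-2-methylpropanoate | C[C@@H](CO[Si](C)(C)C(C)(C)C)C(=O)OC | intermediate
16 | (S)-3-[(tert-butyldimethylsilyl)oxy]-2-methylpropanoic acid | C[C@@H](CO[Si](C)(C)C(C)(C)C)C(=O)O | intermediate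
17 | C8 (S)-3-silyloxy-2-methylpropanoate of 13 | O=C/C=C(\C)C[C@H](OC(=O)[C@@H](C)CO[Si](C)(C)C(C)(C)C)[C@@H](C(=C)C(=O)OC(C)(C)C)[C@@H](O[Si](C)(C)C(C)(C)C)[C@@H]1COC(C)(C)O1 | intermediate
18 | (E)-allylic alcohol from 17 (C2 hydroxymethyl) | OC/C=C(\C)C[C@H](OC(=O)[C@@H](C)CO[Si](C)(C)C(C)(C)C)[C@@H](C(=C)C(=O)OC(C)(C)C)[C@@H](O[Si](C)(C)C(C)(C)C)[C@@H]1COC(C)(C)O1 | intermediate
19 | triol from 18 (acetonide removed) | OC/C=C(\C)C[C@H](OC(=O)[C@@H](C)CO[Si](C)(C)C(C)(C)C)[C@@H](C(=C)C(=O)OC(C)(C)C)[C@@H](O[Si](C)(C)C(C)(C)C)[C@@H](O)CO | intermediate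
20 | α-silyloxy aldehyde (C5 formyl) | OC/C=C(\C)C[C@H](OC(=O)[C@@H](C)CO[Si](C)(C)C(C)(C)C)[C@@H](C(=C)C(=O)OC(C)(C)C)[C@@H](O[Si](C)(C)C(C)(C)C)C=O | intermediate
21 | prop-2-yn-1-ol | C#CCO | starting material
22 | 2-iodoprop-2-en-1-ol | C=C(I)CO | intermediate
23 | tert-butyl[(2-iodoprop-2-en-1-yl)oxy]dimethylsilane | C=C(I)CO[Si](C)(C)C(C)(C)C | intermediate
24 | alkenylchromium reagent from 23, drawn as the dichlorochromium species | C=C(CO[Si](C)(C)C(C)(C)C)[Cr](Cl)Cl | intermediate
25 | bis-allylic diol (C2 primary OH, C5 secondary OH, both C5 epimers) | OC/C=C(\C)C[C@H](OC(=O)[C@@H](C)CO[Si](C)(C)C(C)(C)C)[C@@H](C(=C)C(=O)OC(C)(C)C)[C@@H](O[Si](C)(C)C(C)(C)C)C(O)C(=C)CO[Si](C)(C)C(C)(C)C | intermediate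
26 | C2 methyl carbonate of 25 | COC(=O)OC/C=C(\C)C[C@H](OC(=O)[C@@H](C)CO[Si](C)(C)C(C)(C)C)[C@@H](C(=C)C(=O)OC(C)(C)C)[C@@H](O[Si](C)(C)C(C)(C)C)C(O)C(=C)CO[Si](C)(C)C(C)(C)C | intermediate
27 | C2 methyl carbonate, C5 tert-butyl carbonate of 25 | COC(=O)OC/C=C(\C)C[C@H](OC(=O)[C@@H](C)CO[Si](C)(C)C(C)(C)C)[C@@H](C(=C)C(=O)OC(C)(C)C)[C@@H](O[Si](C)(C)C(C)(C)C)C(OC(=O)OC(C)(C)C)C(=C)CO[Si](C)(C)C(C)(C)C | intermediate
28 | (E)-allylboronate (pinacolboryl on C2) bearing the C5 tert-butyl carbonate | CC1(C)OB(C/C=C(\C)C[C@H](OC(=O)[C@@H](C)CO[Si](C)(C)C(C)(C)C)[C@@H](C(=C)C(=O)OC(C)(C)C)[C@@H](O[Si](C)(C)C(C)(C)C)C(OC(=O)OC(C)(C)C)C(=C)CO[Si](C)(C)C(C)(C)C)OC1(C)C | intermediate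
29 | protected elemane: tert-butyl ester, tris(TBS ether) of 32 | C=C[C@]1(C)C[C@H](OC(=O)[C@@H](C)CO[Si](C)(C)C(C)(C)C)[C@@H](C(=C)C(=O)OC(C)(C)C)[C@@H](O[Si](C)(C)C(C)(C)C)[C@H]1C(=C)CO[Si](C)(C)C(C)(C)C | intermediate
30 | trimethylsilyl ester of 31 | C=C[C@]1(C)C[C@H](OC(=O)[C@@H](C)CO[Si](C)(C)C(C)(C)C)[C@@H](C(=C)C(=O)O[Si](C)(C)C)[C@@H](O[Si](C)(C)C(C)(C)C)[C@H]1C(=C)CO[Si](C)(C)C(C)(C)C | intermediate
31 | tris(TBS ether) of 32 with free carboxylic acid | C=C[C@]1(C)C[C@H](OC(=O)[C@@H](C)CO[Si](C)(C)C(C)(C)C)[C@@H](C(=C)C(=O)O)[C@@H](O[Si](C)(C)C(C)(C)C)[C@H]1C(=C)CO[Si](C)(C)C(C)(C)C | intermediate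
32 | 2-[(1S,2S,3R,4S,6S)-4-ethenyl-2-hydroxy-6-{[(2S)-3-hydroxy-2-methylpropanoyl]oxy}-3-(3-hydroxyprop-1-en-2-yl)-4-methylcyclohexyl]prop-2-enoic acid | C=C[C@]1(C)C[C@H](OC(=O)[C@@H](C)CO)[C@@H](C(=C)C(=O)O)[C@@H](O)[C@H]1C(=C)CO | target

**Step count and risks**
Total: 20 steps. Longest linear sequence: 15 steps (1–6, 8, 11–13, 16–20).

Steps most likely to fail:

1. Step 18. The diboron may borylate both allyl termini, the tethered boronate may transmetalate too slowly so that the π-allyl loses a β-hydrogen to give a diene, or the reductive elimination may couple the wrong termini or the wrong face. The fallback uses known stoichiometric chemistry and sets out from diol 25. Appel bromination (CBr4, PPh3, CH2Cl2, 0 °C) should give the bis(allylic bromide) F1, the secondary allylic position transposing to the primary bromide. Intramolecular coupling of the two allyl bromides with zerovalent nickel (Ni(cod)2, DMF/THF, high dilution), the classical route to 1,2-dialkenylcyclohexanes of this terpene class, should then give 29 directly. If the nickel joins the two primary termini instead, the product is the (1E,5Z)-cyclodeca-1,5-diene F2, which a thermal Cope rearrangement (toluene, 180 °C, sealed tube) should convert through the same chair array into 29, where the route is rejoined.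

2. Step 8. The aldehyde 10 may epimerise at C7 or isomerise into conjugation under the Lewis acid, and facial selectivity may be poor if the acrylate unit and not the silyloxy branch acts as the large Felkin substituent. The fallback puts C8 under reagent control and sets out from 10. Brown methallylboration with (−)-Ipc2B(methallyl), the antipode made from (+)-α-pinene that attacks the Si face (Et2O, −78 °C; NaBO3 work-up), should give the homoallylic alcohol F3. Cross-metathesis of its 1,1-disubstituted alkene with acrolein (second-generation Hoveyda–Grubbs catalyst, CH2Cl2, 40 °C) should then give the (E)-enal 13, where the route is rejoined.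

3. Step 3. The open aqueous Barbier process may give incomplete facial selectivity on the glyceraldehyde, incomplete syn selectivity, or some attack through the α-carbon. The fallback changes to a closed boron transition state and sets out from bromide 4. Copper-catalysed borylation (B2pin2, CuCl cat., KOAc, DMF, rt) should give the 2-(alkoxycarbonyl)allylboronate F4. Its thermal allylboration of 5 (toluene, 80 °C; aqueous work-up) through a Zimmerman–Traxler chair, with the (Z) γ-substituent axial (syn) and the anti preference of (Z)-γ-substituted allylboronates toward glyceraldehyde acetonide, should give 7, where the route is rejoined.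

**Further compounds**
F1 | step 18 | bis(allylic bromide): C2 bromide and transposed C3 bromide on the C4=C5 alkene (geometry mixture) | BrC/C=C(\C)C[C@H](OC(=O)[C@@H](C)CO[Si](C)(C)C(C)(C)C)[C@@H](C(=C)C(=O)OC(C)(C)C)[C@@H](O[Si](C)(C)C(C)(C)C)C=C(CBr)CO[Si](C)(C)C(C)(C)C
F2 | step 18 | (1E,5Z)-cyclodeca-1,5-diene from coupling of the two primary termini | C/C1=C\CC/C(CO[Si](C)(C)C(C)(C)C)=C/[C@H](O[Si](C)(C)C(C)(C)C)[C@H](C(=C)C(=O)OC(C)(C)C)[C@@H](OC(=O)[C@@H](C)CO[Si](C)(C)C(C)(C)C)C1
F3 | step 8 | methallyl adduct of 10 (C8 carbinol set by the borane) | C=C(C)C[C@H](O)[C@@H](C(=C)C(=O)OC(C)(C)C)[C@@H](O[Si](C)(C)C(C)(C)C)[C@@H]1COC(C)(C)O1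
F4 | step 3 | tert-butyl (2E)-4-[(4-methoxybenzyl)oxy]-2-[(pinacolboryl)methyl]but-2-enoate | COc1ccc(COC/C=C(\CB2OC(C)(C)C(C)(C)O2)C(=O)OC(C)(C)C)cc1
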